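The leftover Z opens the argument: after 20.0 h the maple run still holds Z at 7.8% and L at 42.5%, yet L, at one X each, has used 0.0570 M of X, less than the 0.201 M charged.

| flask | Z | G | X | J | remark |
|---|---|---|---|---|---|
| maple | 0.067 M | 0.067 M | 3 equiv | 1.4 mol% | run made earlier |
| alder | 0.15 M | 0.15 M | 3 equiv | 1.4 mol% | run made earlier |
| elm | 0.10 M | 0.10 M | 1.5 equiv | 1.4 mol% | run made earlier |
| flask | 0.10 M | 0.10 M | 3.00 equiv | 1.4 mol% |  |

| run | time / h | L / % | Z / % |
|---|---|---|---|
| maple | 1.50 | 23.1 | 27.5 |
| maple | 3.00 | 31.0 | 18.6 |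
| maple | 6.00 | 37.6 | 11.8 |
| maple | 10.0 | 40.9 | 9.0 |
| maple | 20.0 | 42.5 | 7.8 |
| alder | 2.00 | 46.5 | 3.4 |
| alder | 5.00 | 49.1 | 0.8 |
| alder | 10.0 | 50.7 | 0.9 |
| alder | 15.0 | 49.9 | 0 |
| alder | 20.0 | 50.0 | 0.6 |
| elm | 1.50 | 21.8 | 28.5 |
| elm | 3.00 | 28.2 | 21.7 |
| elm | 6.00 | 31.8 | 17.2 |
| elm | 10.0 | 35.6 | 15.4 |
| elm | 20.0 | 37.0 | 12.6 |

(standard deviation of a reading: 0.5 percentage points)

- J is single-handed; Z and G are mirror images of each other, charged as a racemate, each of them at the stated concentration

- apparent order in X when 50% of the Z and G together are converted (percent change of the rate of making L for one percent more X charged)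

The readings form a ladder. On the first rung Z falls, with the alder run down to 3.4% by 2.00 h. On the next rung the fall slows, as the maple run's Z moves from 9.0% at 10.0 h to 7.8% at 20.0 h, less per hour than between 1.50 h and 3.00 h. My own judgement places the flask's conversion of 50% on the first rung, and I take one X for each converted molecule. The quantity to follow there is the lever of X, charged X over X still present, which is the percent rise of present X for one percent more X charged, with the amount of X used held fixed:

c(X) charged = 0.300 M, c(X) used = 0.100 M

lever = 1.50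

For a rate first order in X, with its other factors held fixed, my reckoning gives this lever as the order. The forecast says 1.6, a little higher, adding: “Reaching that point sooner, with more live catalyst, could push it higher”.

The flask gives 1.9, above the lever, at 1.27 h, when J is 84.4% of the catalyst.

X ⇌ E (K = 0.790, k = 2.30 × 10⁻⁵ s⁻¹); X + J + G → J + D (k = 0.320 M⁻² s⁻¹); J → Q (k = 3.70 × 10⁻⁵ s⁻¹); X + J + Z → J + L (k = 0.790 M⁻² s⁻¹) At 2.50 h the flask holds X at 45.5% of its charge, a lever of 2.20, and E stands at 0.0341 M, which is 11.4% of the X charged.

The runs come from a simulation from invented constants; scatter was added.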